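Retrosynthetic cuts: the O6–C12 lactone bond and the O8 acyl bond go first. The C3 and C8 carbinols go back to ketones. These two carbonyl carbons are then joined (C3–C8), which turns the ten-membered ring into a cis-fused decalin-3,8-diol. Ring B of that decalin is cut at C10–CH3, C1=C10 (metathesis), C2–C3 (allyl addition) and C8–C9 (enolate alkylation).
Enabling feature: C3 and C8 both carry oxygen and lie 1,6 across the ten-membered ring, and the arc C3–C4(CH3)=C5–C6(O)–C7(isopropenyl)–C8 is the six-membered ring of carvone with its cis double bond. The bond to be broken is therefore the carbonyl–CH2 bond of carvone.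
Forward order: ring A is (S)-carvone, oxygenated at C6 and C8, alkylated at C8 and allylated at C3. Ring B is closed by ring-closing metathesis. Pb(OAc)4 then cleaves the ring-fusion glycol and the ten-membered ring appears. The lactone ring is closed last.
Stereochemistry: C7 comes from (S)-carvone; C6 from peracid attack anti to the isopropenyl group; C10 from equatorial methyl addition on the cis-decalin; C8 from hydride delivery by the C10 hydroxyl; C3 from oxazaborolidine control. The two ring-fusion centres of the decalin are temporary.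

Key step: step 11

Remarks on the chemistry
- Numbering and faces: germacrane numbering is used (C3 = carvone carbonyl carbon, C4 = its methyl-bearing carbon, C6 = γ-carbon, C7 = isopropenyl-bearing carbon, C8 = α′-carbon); ring A = C3–C8, ring B = C3, C2, C1, C10, C9, C8; β is a local label for the ring face of the C6 oxygen and α for the face of the C7 isopropenyl group.
- Assumption on facial course: carbon groups enter C8 and C3 anti to the isopropenyl group, so the ring-fusion hydroxyls of the decalin sit on the α face; C10 is therefore built by methyl addition to a ring B ketone from that convex face, which leaves O10 on the β face as the target requires.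
- 3-Bromo-2-methoxyprop-1-ene is taken as a purchasable reagent.
- The 10-hydroxy-3-ketones 24, 25, 27 and 29 may equilibrate with their transannular 3,10-hemiketals; they are drawn in the open keto form, which is the form that reacts.

Step 1
Reactants: 1 (S)-carvone; 2 isopropenyl acetate
Product: 3 (5R)-2-methyl-5-(prop-1-en-2-yl)cyclohexa-1,3-dien-1-yl acetate
Conditions: isopropenyl acetate (excess), TsOH·H2O (cat.), reflux, acetone distilled off
Reagents that add atoms: isopropenyl acetate, CC(=C)OC(C)=O
Why: Acid-catalysed enol ester exchange under equilibrating conditions should give the linear, fully conjugated C3=C4–C5=C6 dienyl acetate, the thermodynamic dienol derivative of a 2-cyclohexenone, without touching C7.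

Step 2
Reactants: 3 dienyl acetate; 4 3-chloroperoxybenzoic acid
Product: 6 (4R,5S)-4-hydroxy-2-methyl-5-(prop-1-en-2-yl)cyclohex-2-en-1-one, via epoxy enol acetate 5 (not isolated)
Conditions: mCPBA (1.05 equiv), dioxane/H2O 9:1, 0 °C → rt
Reagents that add atoms: 3-chloroperoxybenzoic acid, OOC(=O)c1cccc(Cl)c1
Why: Vinylogous Rubottom-type oxidation: the peracid epoxidises the terminal C5=C6 bond of the dienyl ester on the face anti to the adjacent C7 isopropenyl group and the epoxide opens with loss of the acetyl group to the γ-hydroxy enone, which sets C6 with its oxygen β (trans to the isopropenyl group).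

Step 3
Reactants: 6 γ-hydroxy enone; 7 tert-butylchlorodimethylsilane
Product: 8 (4R,5S)-4-[(tert-butyldimethylsilyl)oxy]-2-methyl-5-(prop-1-en-2-yl)cyclohex-2-en-1-one
Conditions: TBSCl, imidazole, DMF, rt
Reagents that add atoms: tert-butylchlorodimethylsilane, CC(C)(C)[Si](C)(C)Cl
Why: Imidazole-promoted silylation of the secondary allylic alcohol; O6 must stay masked until C3 is no longer a ketone, because a free C6 hydroxyl would add to the later cis-enone.

Step 4
Reactants: 8 silyl ether; 9 3-phenyl-2-(phenylsulfonyl)oxaziridine
Product: 11 8β-hydroxy ketone (8 with a hydroxyl at C8 trans to the isopropenyl group), via potassium enolate 10 (not isolated)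
Conditions: KN(SiMe3)2, THF, −78 °C; then 9, −78 °C; aq. NH4Cl
Reagents that add atoms: 3-phenyl-2-(phenylsulfonyl)oxaziridine, O=S(=O)(N1OC1c1ccccc1)c1ccccc1
Why: Kinetic deprotonation at C8 and electrophilic hydroxylation of the enolate with the N-sulfonyloxaziridine (enolate oxidation); oxygen should enter anti to the C7 isopropenyl group, a centre that is levelled again by enolisation in step 6.

Step 5
Reactants: 11 8β-hydroxy ketone; 12 chlorotriethylsilane
Product: 13 8-O-triethylsilyl ether of 11
Conditions: Et3SiCl, imidazole, DMAP (cat.), DMF, 0 °C → rt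
Reagents that add atoms: chlorotriethylsilane, CC[Si](Cl)(CC)CC
Why: Standard silylation of the secondary α-hydroxy ketone; a non-chelating silyl ether on O8 is needed for the enolate alkylation and for the facial control of step 7.

Step 6
Reactants: 13 α-silyloxy ketone; 14 3-bromo-2-methoxyprop-1-ene
Product: 16 C8-quaternary ketone (2-methoxyprop-2-enyl group β and triethylsilyloxy group α at C8), via lithium enolate 15 (not isolated)
Conditions: LiN(iPr)2, THF, −78 °C; DMPU, then 14, −78 → −30 °C
Reagents that add atoms: 3-bromo-2-methoxyprop-1-ene, COC(=C)CBr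
Why: C-Alkylation of the tetrasubstituted α-silyloxy enolate with a reactive allylic bromide (an acetonyl equivalent): the electrophile should enter anti to the adjacent, pseudoaxial C7 isopropenyl group, which places C9 on the β face and O8 on the α face of the new quaternary C8 whatever the configuration of 13.

Step 7
Reactants: 16 C8-quaternary ketone; 17 allylmagnesium bromide
Product: 18 tertiary allylic alcohol (allyl group β and hydroxyl α at C3)
Conditions: CH2=CHCH2MgBr, THF, −78 °C; aq. NH4Cl
Reagents that add atoms: allylmagnesium bromide, C=CC[Mg]Br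
Why: 1,2-Addition of the allyl Grignard reagent to the enone carbonyl: in the half-chair with equatorial isopropenyl the C8 silyloxy group is axial on the α face, so axial attack anti to that C–O bond (polar Felkin–Anh) should bring the allyl group in from the β face, cis to the C8 side chain, and set C3 with its hydroxyl α, cis to O8.

Step 8
Reactants: 18 diene
Product: 19 cis-fused bicyclic enol ether (ring B with C1=C10–OCH3; 3α-hydroxyl; 8α-triethylsilyloxy)
Conditions: second-generation Grubbs catalyst RuCl2(=CHPh)(H2IMes)(PCy3) (5 mol %), toluene, 70 °C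
Reagents that add atoms: none
Why: Ring-closing metathesis of the monosubstituted allyl alkene onto the 1,1-disubstituted enol ether closes six-membered ring B as its cyclic enol ether; the two chains are cis on adjacent carbons, while the isopropenyl group (trans to the allyl group across ring A) and the trisubstituted ring alkene cannot ring-close.

Step 9
Reactants: 19 bicyclic enol ether; 20 water
Product: 21 cis-decalin-3α,8α-diol-10-one (6β-silyloxy; 7α-isopropenyl; C4=C5)
Conditions: 0.5 M aq. HCl, THF, 0 °C → rt
Reagents that add atoms: water, O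
Why: Acid hydrolysis of the enol ether unveils the C10 ketone, and the same medium cleaves the tertiary triethylsilyl ether, which is far more acid-labile than the secondary tert-butyldimethylsilyl ether.

Step 10
Reactants: 21 diol ketone; 22 methylmagnesium bromide
Product: 23 cis-decalin triol (3α,8α,10β-trihydroxy; 10α-methyl, 10S; 6β-silyloxy; 7α-isopropenyl)
Conditions: CH3MgBr (4 equiv), CeCl3, THF, −78 → −20 °C; aq. NH4Cl
Reagents that add atoms: methylmagnesium bromide, C[Mg]Br
Why: Grignard addition to the ring B ketone: in the favoured cis-decalin conformer the C8–C7 bond is axial on the β face of ring B, so the methyl group should enter equatorially from the α (convex) face, the face of the ring-fusion hydroxyls, and leave the C10 hydroxyl on the β face (10S).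

Step 11
Reactants: 23 cis-decalin triol
Product: 24 (4Z,6R,7S,10S)-6-[(tert-butyldimethylsilyl)oxy]-10-hydroxygermacra-4,11(13)-diene-3,8-dione
Conditions: Pb(OAc)4 (1.05 equiv), CH2Cl2, −20 → 0 °C, 10 min; cold filtration, used at once
Reagents that add atoms: none
Why: Lead tetraacetate (tetravalent lead) exchanges two acetates for the cis C3 and C8 hydroxyls to give a five-membered cyclic lead diester, which fragments in a two-electron step to the C3 and C8 carbonyl groups and lead diacetate (Criegee glycol cleavage, used here as a ring expansion of a fused bicyclic diol). No ring is closed by bond formation: the ten-membered ring is the perimeter of the decalin and appears when the shared C3–C8 bond is removed, so there is no mode of cyclisation to control. No stereocentre is created; C6, C7 and C10 are carried over, the two temporary ring-fusion centres vanish, and the (Z)-C4=C5 geometry is inherited from the cyclohexene. The step needs site selectivity, and only the vicinal cis-diol can chelate lead; the isolated tertiary C10 hydroxyl, the silyl ether and the alkenes should be inert at 0 °C. Because 24 carries a β-silyloxy group and a β-hydroxyl next to the new C8 ketone, the reaction is run cold, without amine base, and 24 is reduced at once.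

Step 12
Reactants: 24 enedione
Product: 25 (8R)-alcohol (8α-hydroxyl, 1,3-anti to the 10β-hydroxyl; C3 enone kept)
Conditions: Me4NBH(OAc)3 (5 equiv), MeCN/AcOH 1:1, −30 °C
Reagents that add atoms: none
Why: Saksena–Evans hydroxyl-directed reduction: the C10 hydroxyl exchanges onto boron and delivers hydride through a six-membered transition state to the β-carbonyl at C8 from its own face, which should give the 1,3-anti (8R) alcohol, while the enone, which has no β-hydroxyl, is not reduced by the acyloxyborohydride.

Step 13
Reactants: 25 diol; 26 isobutyric anhydride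
Product: 27 8-isobutyrate (8α-(2-methylpropanoyloxy) enone with free 10β-hydroxyl)
Conditions: (i-PrCO)2O, Et3N, DMAP (cat.), CH2Cl2, 0 °C → rt
Reagents that add atoms: isobutyric anhydride, CC(C)C(=O)OC(=O)C(C)C
Why: DMAP-catalysed acylation of the only secondary hydroxyl; the tertiary C10 hydroxyl should not react under these conditions.

Step 14
Reactants: 27 isobutyrate; 28 tert-butyl hydroperoxide
Product: 29 primary allylic alcohol (12-hydroxy derivative of 27)
Conditions: SeO2 (0.3 equiv), t-BuOOH (3 equiv), CH2Cl2, rt
Reagents that add atoms: tert-butyl hydroperoxide, CC(C)(C)OO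
Why: SeO2-catalysed allylic hydroxylation (ene reaction, then [2,3]-sigmatropic shift, oxygen relayed from the hydroperoxide through selenium) at the methyl group of the 1,1-disubstituted isopropenyl alkene; the C4=C5 alkene is deactivated by conjugation with the C3 ketone, which is why this oxidation is placed before the C3 reduction.

Step 15
Reactants: 29 hydroxy enone
Product: 30 (3S)-allylic alcohol (3α,10β,12-triol 8-isobutyrate)
Conditions: (R)-2-methyl-CBS-oxazaborolidine (0.3 equiv), catecholborane (4 equiv), toluene, −78 → −40 °C
Reagents that add atoms: none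
Why: Corey–Bakshi–Shibata reduction: the enone is reduced 1,2 with the trisubstituted alkenyl carbon C4 as the large and the C2 methylene as the small ketone substituent, so the (R)-oxazaborolidine should deliver hydride to the β face and give the (3S) allylic alcohol; ester, silyl ether and alkenes are left untouched.

Step 16
Reactants: 30 triol
Product: 31 enal (12-aldehyde; 2-substituted acrolein)
Conditions: TEMPO (0.2 equiv), PhI(OAc)2 (1.2 equiv), CH2Cl2, rt
Reagents that add atoms: none
Why: Oxoammonium (TEMPO/PhI(OAc)2) oxidation, selective for the primary allylic alcohol over the secondary C3 and the tertiary C10 hydroxyls.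

Step 17
Reactants: 31 enal; 32 sodium chlorite
Product: 33 acrylic acid (12-oic acid)
Conditions: NaClO2, NaH2PO4, 2-methylbut-2-ene, t-BuOH/H2O, 0 °C → rt
Reagents that add atoms: sodium chlorite, [Na+].[O-]Cl=O
Why: Pinnick oxidation of the enal to the acrylic acid; chlorite does not oxidise the secondary allylic alcohol, and the hypochlorite formed is trapped by 2-methylbut-2-ene.

Step 18
Reactants: 33 acrylic acid
Product: 35 (3S,4Z,6R,7R,8R,10S)-3,10-dihydroxy-8-(2-methylpropanoyloxy)germacra-4,11(13)-dien-12,6-olide (target), via hydroxy acid 34 (not isolated)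
Conditions: HF·pyridine, THF, 0 °C → rt
Reagents that add atoms: none
Why: Desilylation with HF·pyridine frees the C6 hydroxyl, which closes the five-membered lactone onto the acrylic acid under the same acidic conditions (γ-lactonisation); O8 is acylated and the C3 and C10 hydroxyls are too remote, so only the 6,12-olide can form.

Compound list
1 | (S)-carvone, (5S)-2-methyl-5-(prop-1-en-2-yl)cyclohex-2-en-1-one | CC1=CC[C@H](C(C)=C)CC1=O | starting material
2 | isopropenyl acetate (prop-1-en-2-yl acetate) | CC(=C)OC(C)=O | starting material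
3 | (5R)-2-methyl-5-(prop-1-en-2-yl)cyclohexa-1,3-dien-1-yl acetate (linear dienyl acetate, C3=C4 and C5=C6) | CC(=C)[C@H]1C=CC(C)=C(OC(C)=O)C1 | intermediate
4 | 3-chloroperoxybenzoic acid | OOC(=O)c1cccc(Cl)c1 | starting material
5 | 5,6-epoxide of 3 (oxirane oxygen β, trans to the isopropenyl group) | CC(=C)[C@H]1[C@@H]2O[C@@H]2C(C)=C(OC(C)=O)C1 | intermediate (not isolated)
6 | (4R,5S)-4-hydroxy-2-methyl-5-(prop-1-en-2-yl)cyclohex-2-en-1-one (6β-hydroxyl, trans to isopropenyl) | CC(=C)[C@H]1[C@H](O)C=C(C)C(=O)C1 | intermediate
7 | tert-butylchlorodimethylsilane | CC(C)(C)[Si](C)(C)Cl | starting material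
8 | (4R,5S)-4-[(tert-butyldimethylsilyl)oxy]-2-methyl-5-(prop-1-en-2-yl)cyclohex-2-en-1-one | CC(=C)[C@H]1[C@H](O[Si](C)(C)C(C)(C)C)C=C(C)C(=O)C1 | intermediate
9 | 3-phenyl-2-(phenylsulfonyl)oxaziridine (racemic) | O=S(=O)(N1OC1c1ccccc1)c1ccccc1 | starting material
10 | potassium enolate of 8 (C3–OK, C3=C8; KC16H27O2Si) | CC(=C)[C@H]1[C@H](O[Si](C)(C)C(C)(C)C)C=C(C)C([O-])=C1.[K+] | intermediate (not isolated)
11 | 8β-hydroxy ketone: 8 with a hydroxyl at C8, trans to the isopropenyl group | CC(=C)[C@H]1[C@H](O[Si](C)(C)C(C)(C)C)C=C(C)C(=O)[C@@H]1O | intermediate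
12 | chlorotriethylsilane | CC[Si](Cl)(CC)CC | starting material
13 | 8-O-triethylsilyl ether of 11 | CC(=C)[C@H]1[C@H](O[Si](C)(C)C(C)(C)C)C=C(C)C(=O)[C@@H]1O[Si](CC)(CC)CC | intermediate
14 | 3-bromo-2-methoxyprop-1-ene | COC(=C)CBr | starting material
15 | lithium enolate of 13 (C3–OLi, C3=C8; LiC22H41O3Si2) | CC(=C)[C@H]1[C@H](O[Si](C)(C)C(C)(C)C)C=C(C)C([O-])=C1O[Si](CC)(CC)CC.[Li+] | intermediate (not isolated)
16 | C8-quaternary ketone: 8β-(2-methoxyprop-2-enyl), 8α-triethylsilyloxy, 6β-silyloxy, 7α-isopropenyl | CC(=C)[C@H]1[C@H](O[Si](C)(C)C(C)(C)C)C=C(C)C(=O)[C@]1(O[Si](CC)(CC)CC)CC(=C)OC | intermediate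
17 | allylmagnesium bromide | C=CC[Mg]Br | starting material
18 | tertiary allylic alcohol: 3β-allyl, 3α-hydroxyl, otherwise as 16 | CC(=C)[C@H]1[C@H](O[Si](C)(C)C(C)(C)C)C=C(C)[C@](O)(CC=C)[C@]1(O[Si](CC)(CC)CC)CC(=C)OC | intermediate
19 | cis-fused bicyclic enol ether: ring B with C1=C10–OCH3, 3α-hydroxyl, 8α-triethylsilyloxy | CC(=C)[C@H]1[C@H](O[Si](C)(C)C(C)(C)C)C=C(C)[C@]2(O)CC=C(OC)C[C@]12O[Si](CC)(CC)CC | intermediate
20 | water | O | starting material
21 | cis-decalin-3α,8α-diol-10-one (6β-silyloxy, 7α-isopropenyl, C4=C5) | CC(=C)[C@H]1[C@H](O[Si](C)(C)C(C)(C)C)C=C(C)[C@]2(O)CCC(=O)C[C@]12O | intermediate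
22 | methylmagnesium bromide | C[Mg]Br | starting material
23 | cis-decalin triol: 3α,8α,10β-trihydroxy, 10α-methyl (10S), 6β-silyloxy, 7α-isopropenyl, C4=C5 | CC(=C)[C@H]1[C@H](O[Si](C)(C)C(C)(C)C)C=C(C)[C@]2(O)CC[C@](C)(O)C[C@]12O | intermediate
24 | (4Z,6R,7S,10S)-6-[(tert-butyldimethylsilyl)oxy]-10-hydroxygermacra-4,11(13)-diene-3,8-dione | CC(=C)[C@H]1[C@H](O[Si](C)(C)C(C)(C)C)/C=C(/C)C(=O)CC[C@](C)(O)CC1=O | intermediate
25 | (8R)-alcohol: 8α,10β-dihydroxy-3-ketone (1,3-anti diol) | CC(=C)[C@H]1[C@H](O[Si](C)(C)C(C)(C)C)/C=C(/C)C(=O)CC[C@](C)(O)C[C@H]1O | intermediate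
26 | isobutyric anhydride (2-methylpropanoic anhydride) | CC(C)C(=O)OC(=O)C(C)C | starting material
27 | 8-isobutyrate of 25 | CC(=C)[C@H]1[C@H](O[Si](C)(C)C(C)(C)C)/C=C(/C)C(=O)CC[C@](C)(O)C[C@H]1OC(=O)C(C)C | intermediate
28 | tert-butyl hydroperoxide | CC(C)(C)OO | starting material
29 | 12-hydroxy derivative of 27 (primary allylic alcohol) | OCC(=C)[C@H]1[C@H](O[Si](C)(C)C(C)(C)C)/C=C(/C)C(=O)CC[C@](C)(O)C[C@H]1OC(=O)C(C)C | intermediate
30 | (3S)-allylic alcohol: 3α,10β,12-triol 8-isobutyrate | OCC(=C)[C@H]1[C@H](O[Si](C)(C)C(C)(C)C)/C=C(/C)[C@@H](O)CC[C@](C)(O)C[C@H]1OC(=O)C(C)C | intermediate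
31 | enal: 12-aldehyde of 30 | O=CC(=C)[C@H]1[C@H](O[Si](C)(C)C(C)(C)C)/C=C(/C)[C@@H](O)CC[C@](C)(O)C[C@H]1OC(=O)C(C)C | intermediate
32 | sodium chlorite | [Na+].[O-]Cl=O | starting material
33 | acrylic acid: 12-oic acid of 30 | OC(=O)C(=C)[C@H]1[C@H](O[Si](C)(C)C(C)(C)C)/C=C(/C)[C@@H](O)CC[C@](C)(O)C[C@H]1OC(=O)C(C)C | intermediate
34 | 6β-hydroxy acid (33 without the silyl group) | OC(=O)C(=C)[C@H]1[C@H](O)/C=C(/C)[C@@H](O)CC[C@](C)(O)C[C@H]1OC(=O)C(C)C | intermediate (not isolated)
35 | (3S,4Z,6R,7R,8R,10S)-3,10-dihydroxy-8-(2-methylpropanoyloxy)germacra-4,11(13)-dien-12,6-olide | C=C1C(=O)O[C@@H]2/C=C(/C)[C@@H](O)CC[C@](C)(O)C[C@@H](OC(=O)C(C)C)[C@@H]12 | target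

Total step count: 18. Longest linear sequence: 18 steps, all from (S)-carvone; the other starting materials are purchased reagents.

Steps most likely to fail

1. Step 15, loss of facial control. The ten-membered ring is flexible, the C10 hydroxyl sits across the ring from C3, and ring–chain tautomerism to the 3,10-hemiketal can hide the ketone, so catalyst control may be eroded or the reduction may stall. The fallback sets out from 27 and returns at 30; it uses the ring's own facial bias and then corrects it. Luche reduction of 27 (NaBH4, CeCl3·7H2O, MeOH, −78 °C) should give the allylic alcohol favoured by the ring. If this is the (3R)-alcohol F1, Mitsunobu inversion with 4-nitrobenzoic acid (PPh3, diisopropyl azodicarboxylate, toluene, 0 °C) should give the (3S)-4-nitrobenzoate F2; a (3S)-alcohol would simply be acylated to the same ester. The SeO2/t-BuOOH oxidation of step 14 is then run on F2, whose C4=C5 alkene is deactivated by two allylic oxygen substituents, to give the 12-hydroxy ester F3. Brief treatment with K2CO3 in MeOH at 0 °C should remove the activated benzoate, but not the hindered isobutyrate, and give 30.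

2. Step 14, poor site selectivity and over-oxidation. Ene reaction at C7–H or at the ring alkene (if the enone is tied up as the hemiketal), oxidation of the C2 methylene next to the ketone and partial over-oxidation to the enal may all lower the throughput. The fallback sets out from 27 and returns at 29; it chlorinates instead of oxygenating. Ene-type allylic chlorination with hypochlorous acid (Ca(OCl)2, solid CO2, CH2Cl2/H2O, 0 °C), which is selective for the electron-rich 1,1-disubstituted alkene, should give the allylic chloride F4. Displacement with HCO2Na (Bu4NI cat., DMF, 40 °C) should give the formate F5, and NaHCO3 in MeOH cleaves the formate to 29.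

3. Step 12, loss of the directing effect. Transannular hemiketal formation ties up the C10 hydroxyl that must bind boron, and the C8 ketone of 24 can lose the C6 silyloxy group by β-elimination while it waits. The fallback sets out from 23 and returns at 25; the hydride is tethered to O10 before the ketones exist. The least hindered tertiary hydroxyl of 23 is silylated with chlorodiisopropylsilane (imidazole, DMF, 0 °C) to the 10-O-diisopropylsilyl ether F6. Pb(OAc)4 cleavage as in step 11 should give the 10-O-silylated enedione F7, which cannot form a hemiketal. SnCl4 (CH2Cl2, −78 °C) then triggers intramolecular hydrosilylation of the β-silyloxy ketone, which is anti-selective, and should give the cyclic 8,10-O-diisopropylsilylene acetal F8. Buffered HF·pyridine (pyridine, THF, 0 °C) removes the silylene, but not the tert-butyldimethylsilyl ether, and gives 25.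

Further compounds
F1 | step 15 | (3R)-allylic alcohol from Luche reduction of 27 (3β-hydroxyl) | CC(=C)[C@H]1[C@H](O[Si](C)(C)C(C)(C)C)/C=C(/C)[C@H](O)CC[C@](C)(O)C[C@H]1OC(=O)C(C)C
F2 | step 15 | (3S)-4-nitrobenzoate (3α-ester) of the 8-isobutyrate | CC(=C)[C@H]1[C@H](O[Si](C)(C)C(C)(C)C)/C=C(/C)[C@@H](OC(=O)c2ccc(cc2)[N+](=O)[O-])CC[C@](C)(O)C[C@H]1OC(=O)C(C)C
F3 | step 15 | 12-hydroxy derivative of F2 | OCC(=C)[C@H]1[C@H](O[Si](C)(C)C(C)(C)C)/C=C(/C)[C@@H](OC(=O)c2ccc(cc2)[N+](=O)[O-])CC[C@](C)(O)C[C@H]1OC(=O)C(C)C
F4 | step 14 | 12-chloro derivative of 27 (allylic chloride) | ClCC(=C)[C@H]1[C@H](O[Si](C)(C)C(C)(C)C)/C=C(/C)C(=O)CC[C@](C)(O)C[C@H]1OC(=O)C(C)C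
F5 | step 14 | 12-formate of 29 | O=COCC(=C)[C@H]1[C@H](O[Si](C)(C)C(C)(C)C)/C=C(/C)C(=O)CC[C@](C)(O)C[C@H]1OC(=O)C(C)C
F6 | step 12 | 10-O-diisopropylsilyl ether of triol 23 | CC(=C)[C@H]1[C@H](O[Si](C)(C)C(C)(C)C)C=C(C)[C@]2(O)CC[C@](C)(O[SiH](C(C)C)C(C)C)C[C@]12O
F7 | step 12 | 10-O-diisopropylsilyl ether of enedione 24 | CC(=C)[C@H]1[C@H](O[Si](C)(C)C(C)(C)C)/C=C(/C)C(=O)CC[C@](C)(O[SiH](C(C)C)C(C)C)CC1=O
F8 | step 12 | 8,10-O-diisopropylsilylene acetal of diol 25 | CC(=C)[C@H]1[C@H](O[Si](C)(C)C(C)(C)C)/C=C(/C)C(=O)CC[C@@]2(C)C[C@H]1O[Si](C(C)C)(C(C)C)O2
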